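## Retrosynthetic overview
1. The last operations are hydrogenolysis of three benzyl ethers (5-O, 7-O, 5'-O), preceded by 3-O-methylation and by C3 hydroxylation of a tri-O-benzyl flavone.
2. Ring C is the only ring built in the route, by oxidative cyclisation of a 2'-hydroxychalcone. Rings A and B are bought as arenes.
3. The key C–C bond (the future C2–C3) comes from a Claisen–Schmidt aldol condensation of a ring A methyl ketone with a ring B aldehyde.
4. The ring A ketone comes from 2,4,6-trihydroxyacetophenone by dibenzylation, 3,5-dibromination and double copper-catalysed methoxylation. Its substitution pattern is symmetric, so ring closure has no regiochemical issue.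
5. The ring B aldehyde comes from 2,4-dimethoxybenzaldehyde by Baeyer–Villiger oxidation, benzylation and Vilsmeier–Haack formylation.

Assumption: the target is a planar, achiral flavone with no stereocentre, so "single enantiomer" needs no stereocontrol. The stereocentres of transient intermediates are racemic and are destroyed within the same step.

## Route

Step 1
Reactants: 1 2,4,6-trihydroxyacetophenone
Product: 2 1-[2,4-bis(benzyloxy)-6-hydroxyphenyl]ethan-1-one
Conditions: BnBr (2.1 equiv), K2CO3 (2.5 equiv), DMF, rt → 50 °C, 5 h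
Reagents that add atoms: benzyl bromide BrCc1ccccc1
Why: Williamson ether synthesis under weak base alkylates the para OH and one of the two equivalent ortho OH groups, while the last ortho OH is locked in a strong hydrogen bond to the acetyl carbonyl and stays free when BnBr is limited to about two equivalents.

Step 2
Reactants: 2 1-[2,4-bis(benzyloxy)-6-hydroxyphenyl]ethan-1-one
Product: 3 1-[2,4-bis(benzyloxy)-3,5-dibromo-6-hydroxyphenyl]ethan-1-one
Conditions: NBS (2.1 equiv), MeCN, 0 °C → rt, dark, 2 h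
Reagents that add atoms: N-bromosuccinimide O=C1CCC(=O)N1Br
Why: Electrophilic aromatic bromination takes the only two free ring positions, each ortho or para to three oxygen donors, so ionic NBS bromination in the dark outruns attack at the acetyl CH3 or the benzylic CH2 groups.

Step 3
Reactants: 3 1-[2,4-bis(benzyloxy)-3,5-dibromo-6-hydroxyphenyl]ethan-1-one
Product: 4 1-[2,4-bis(benzyloxy)-6-hydroxy-3,5-dimethoxyphenyl]ethan-1-one
Conditions: NaOMe (25% in MeOH, 10 equiv), CuBr (0.4 equiv), DMF, 100 °C, Ar, 8 h; then 1 M HCl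
Reagents that add atoms: sodium methoxide C[O-].[Na+]
Why: Ullmann-type copper-catalysed C–O coupling (the reaction that turns 3,5-dibromo-4-hydroxybenzaldehyde into syringaldehyde) replaces both aryl bromides by methoxide, the benzyl ethers being inert to base and the doubly ortho-substituted ketone too hindered to self-condense.

Step 4
Reactants: 5 2,4-dimethoxybenzaldehyde
Product: 7 2,4-dimethoxyphenol, via aryl formate 6 (not isolated)
Conditions: mCPBA (1.3 equiv), CH2Cl2, 0 °C → rt, 6 h; aq NaHCO3 wash, concentrate; then MeOH, K2CO3 (10 mol %), rt, 1 h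
Reagents that add atoms: 3-chloroperoxybenzoic acid OOC(=O)c1cccc(Cl)c1
Why: In this Baeyer–Villiger oxidation of an electron-rich benzaldehyde (Dakin-type outcome) the 2,4-dimethoxyphenyl group migrates in preference to hydride, and the formate is removed by mild base-catalysed methanolysis.

Step 5
Reactants: 7 2,4-dimethoxyphenol
Product: 8 1-(benzyloxy)-2,4-dimethoxybenzene
Conditions: BnBr (1.1 equiv), K2CO3 (1.5 equiv), acetone, reflux, 6 h
Reagents that add atoms: benzyl bromide BrCc1ccccc1
Why: Williamson ether synthesis on the only acidic OH of the molecule is clean and high yielding.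

Step 6
Reactants: 8 1-(benzyloxy)-2,4-dimethoxybenzene
Product: 10 5-(benzyloxy)-2,4-dimethoxybenzaldehyde, via aryl iminium chloride 9 (not isolated)
Conditions: POCl3 (1.5 equiv), DMF, 0 °C → 60 °C, 3 h; then ice-water, 1 h
Reagents that add atoms: N,N-dimethylformamide CN(C)C=O (formyl carbon); water O (carbonyl oxygen)
Why: In the Vilsmeier–Haack formylation the chloroiminium ion attacks the position para to one OMe and ortho to the other (the selectivity that gives 2,4,5-trimethoxybenzaldehyde from 1,2,4-trimethoxybenzene), the site between the two OMe groups being hindered, and water hydrolyses the iminium salt without touching the benzyl ether.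

Step 7
Reactants: 4 1-[2,4-bis(benzyloxy)-6-hydroxy-3,5-dimethoxyphenyl]ethan-1-one; 10 5-(benzyloxy)-2,4-dimethoxybenzaldehyde
Product: 12 (E)-1-[2,4-bis(benzyloxy)-6-hydroxy-3,5-dimethoxyphenyl]-3-[5-(benzyloxy)-2,4-dimethoxyphenyl]prop-2-en-1-one, via racemic aldol 11 (not isolated)
Conditions: KOH (50% aq, 15 equiv), EtOH, rt → 40 °C, 48 h; then 1 M HCl, 0 °C
Reagents that add atoms: none
Why: In this Claisen–Schmidt crossed aldol condensation only the ketone can form an enolate and only the aldehyde is an accessible electrophile, so one cross product forms, and E1cB loss of water from the racemic aldol gives the conjugated E-enone and erases the carbinol stereocentre.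

Step 8
Reactants: 12 (E)-1-[2,4-bis(benzyloxy)-6-hydroxy-3,5-dimethoxyphenyl]-3-[5-(benzyloxy)-2,4-dimethoxyphenyl]prop-2-en-1-one
Product: 14 5,7-bis(benzyloxy)-2-[5-(benzyloxy)-2,4-dimethoxyphenyl]-6,8-dimethoxy-4H-chromen-4-one, via racemic flavanone 13 (not isolated)
Conditions: I2 (10 mol %), DMSO, 120 °C, 3 h
Reagents that add atoms: none
Why: In the iodine-catalysed oxidative cyclisation of a 2'-hydroxychalcone, oxa-Michael addition of the only free phenol closes ring C, alpha-iodination followed by HI loss aromatises it while DMSO reoxidises HI to I2, and the racemic C2 centre of the flavanone disappears.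

Step 9
Reactants: 14 5,7-bis(benzyloxy)-2-[5-(benzyloxy)-2,4-dimethoxyphenyl]-6,8-dimethoxy-4H-chromen-4-one
Product: 16 5,7-bis(benzyloxy)-2-[5-(benzyloxy)-2,4-dimethoxyphenyl]-3-hydroxy-6,8-dimethoxy-4H-chromen-4-one, via racemic flavone epoxide 15 (not isolated)
Conditions: DMDO (ca. 0.08 M in acetone, 3 equiv), CH2Cl2, 0 °C → rt, 12 h; then p-TsOH·H2O (5 mol %), CH2Cl2, rt, 1 h
Reagents that add atoms: dimethyldioxirane CC1(C)OO1
Why: Epoxidation of the C2=C3 enol-ether bond by a neutral electrophilic oxidant, then acid-catalysed opening at the oxocarbenium-stabilised C2 and loss of H3, gives the aromatic 3-hydroxychromone, so both racemic epoxide stereocentres vanish.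

Step 10
Reactants: 16 5,7-bis(benzyloxy)-2-[5-(benzyloxy)-2,4-dimethoxyphenyl]-3-hydroxy-6,8-dimethoxy-4H-chromen-4-one
Product: 17 5,7-bis(benzyloxy)-2-[5-(benzyloxy)-2,4-dimethoxyphenyl]-3,6,8-trimethoxy-4H-chromen-4-one
Conditions: MeI (1.5 equiv), K2CO3 (2 equiv), DMF, rt, 6 h
Reagents that add atoms: iodomethane CI
Why: Williamson O-methylation has only one possible site, the acidic enolic 3-OH, because every other oxygen is already an ether.

Step 11
Reactants: 17 5,7-bis(benzyloxy)-2-[5-(benzyloxy)-2,4-dimethoxyphenyl]-3,6,8-trimethoxy-4H-chromen-4-one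
Product: 18 5,7-dihydroxy-2-(5-hydroxy-2,4-dimethoxyphenyl)-3,6,8-trimethoxy-4H-chromen-4-one
Conditions: H2 (1 atm), 10% Pd/C, EtOAc–MeOH 1:1, rt, 5 h
Reagents that add atoms: none
Why: Catalytic hydrogenolysis cleaves the three benzylic C–O bonds, while the methyl ethers and the fully substituted aromatic pyranone C2=C3 bond are not reduced at 1 atm and room temperature, and the product has no stereocentre.

## Compound list
1 | 2,4,6-trihydroxyacetophenone (sold as the monohydrate) | CC(=O)c1c(O)cc(O)cc1O | starting material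
2 | 1-[2,4-bis(benzyloxy)-6-hydroxyphenyl]ethan-1-one | CC(=O)c1c(O)cc(OCc2ccccc2)cc1OCc1ccccc1 | intermediate
3 | 1-[2,4-bis(benzyloxy)-3,5-dibromo-6-hydroxyphenyl]ethan-1-one | CC(=O)c1c(O)c(Br)c(OCc2ccccc2)c(Br)c1OCc1ccccc1 | intermediate
4 | 1-[2,4-bis(benzyloxy)-6-hydroxy-3,5-dimethoxyphenyl]ethan-1-one | CC(=O)c1c(O)c(OC)c(OCc2ccccc2)c(OC)c1OCc1ccccc1 | intermediate
5 | 2,4-dimethoxybenzaldehyde | COc1ccc(C=O)c(OC)c1 | starting material
6 | 2,4-dimethoxyphenyl formate (not isolated) | COc1ccc(OC=O)c(OC)c1 | intermediate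
7 | 2,4-dimethoxyphenol | COc1ccc(O)c(OC)c1 | intermediate
8 | 1-(benzyloxy)-2,4-dimethoxybenzene | COc1ccc(OCc2ccccc2)c(OC)c1 | intermediate
9 | N-{[5-(benzyloxy)-2,4-dimethoxyphenyl]methylidene}-N-methylmethanaminium chloride (not isolated) | COc1cc(OC)c(C=[N+](C)C)cc1OCc1ccccc1.[Cl-] | intermediate
10 | 5-(benzyloxy)-2,4-dimethoxybenzaldehyde | COc1cc(OC)c(C=O)cc1OCc1ccccc1 | intermediate
11 | rac-1-[2,4-bis(benzyloxy)-6-hydroxy-3,5-dimethoxyphenyl]-3-[5-(benzyloxy)-2,4-dimethoxyphenyl]-3-hydroxypropan-1-one (not isolated, racemic) | COc1cc(OC)c(C(O)CC(=O)c2c(O)c(OC)c(OCc3ccccc3)c(OC)c2OCc2ccccc2)cc1OCc1ccccc1 | intermediate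
12 | (E)-1-[2,4-bis(benzyloxy)-6-hydroxy-3,5-dimethoxyphenyl]-3-[5-(benzyloxy)-2,4-dimethoxyphenyl]prop-2-en-1-one | COc1cc(OC)c(/C=C/C(=O)c2c(O)c(OC)c(OCc3ccccc3)c(OC)c2OCc2ccccc2)cc1OCc1ccccc1 | intermediate
13 | rac-5,7-bis(benzyloxy)-2-[5-(benzyloxy)-2,4-dimethoxyphenyl]-6,8-dimethoxychroman-4-one (not isolated, racemic) | COc1cc(OC)c(C2CC(=O)c3c(OCc4ccccc4)c(OC)c(OCc4ccccc4)c(OC)c3O2)cc1OCc1ccccc1 | intermediate
14 | 5,7-bis(benzyloxy)-2-[5-(benzyloxy)-2,4-dimethoxyphenyl]-6,8-dimethoxy-4H-chromen-4-one | COc1cc(OC)c(-c2cc(=O)c3c(OCc4ccccc4)c(OC)c(OCc4ccccc4)c(OC)c3o2)cc1OCc1ccccc1 | intermediate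
15 | rac-2,3-epoxide of 14 (2,3-epoxychroman-4-one, not isolated, racemic) | COc1cc(OC)c(C23OC2C(=O)c2c(OCc4ccccc4)c(OC)c(OCc4ccccc4)c(OC)c2O3)cc1OCc1ccccc1 | intermediate
16 | 5,7-bis(benzyloxy)-2-[5-(benzyloxy)-2,4-dimethoxyphenyl]-3-hydroxy-6,8-dimethoxy-4H-chromen-4-one | COc1cc(OC)c(-c2oc3c(OC)c(OCc4ccccc4)c(OC)c(OCc4ccccc4)c3c(=O)c2O)cc1OCc1ccccc1 | intermediate
17 | 5,7-bis(benzyloxy)-2-[5-(benzyloxy)-2,4-dimethoxyphenyl]-3,6,8-trimethoxy-4H-chromen-4-one | COc1cc(OC)c(-c2oc3c(OC)c(OCc4ccccc4)c(OC)c(OCc4ccccc4)c3c(=O)c2OC)cc1OCc1ccccc1 | intermediate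
18 | 5,7-dihydroxy-2-(5-hydroxy-2,4-dimethoxyphenyl)-3,6,8-trimethoxy-4H-chromen-4-one (achiral) | COc1cc(OC)c(-c2oc3c(OC)c(O)c(OC)c(O)c3c(=O)c2OC)cc1O | target

## Step count and risks
Total steps: 11. Longest linear sequence: 8 (steps 1–3 or 4–6, then 7–11).

**Risk 1, step 3.** Each bromide is flanked by two oxygen substituents, and the substrate carries a phenoxide and an enolisable ketone. Hydrodebromination or an incomplete second exchange are the likely failures.
- The fallback moves the C–O coupling behind ring C formation. There the substrate has no phenoxide and no methyl ketone, and the arene is less electron rich.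
- It sets out from 3, which is condensed with 10 (KOH, EtOH) to (E)-1-[2,4-bis(benzyloxy)-3,5-dibromo-6-hydroxyphenyl]-3-[5-(benzyloxy)-2,4-dimethoxyphenyl]prop-2-en-1-one F1.
- I2 in DMSO then closes ring C to 5,7-bis(benzyloxy)-2-[5-(benzyloxy)-2,4-dimethoxyphenyl]-6,8-dibromo-4H-chromen-4-one F2.
- NaOMe/CuBr in DMF–MeOH exchanges both bromides, and the fallback comes back to the route at 14.

**Risk 2, step 8.** HI formed at 120 °C can cleave the chelation-labile 5-O-benzyl ether or iodinate the very electron-rich ring B.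
- The fallback avoids the flavone altogether by an Algar–Flynn–Oyamada oxidation.
- It sets out from 12, which is treated with 30% H2O2 and aqueous NaOH in MeOH at 0 °C → rt.
- This passes through rac-trans-5,7-bis(benzyloxy)-2-[5-(benzyloxy)-2,4-dimethoxyphenyl]-3-hydroxy-6,8-dimethoxychroman-4-one F3, which is oxidised further in the same flask.
- It comes back to the route at 16 and so bypasses steps 8 and 9. The aurone is the by-product to remove by chromatography.

**Risk 3, step 9.** The C2=C3 bond is a sluggish partner for DMDO, so the excess oxidant can attack the polyalkoxy rings or the benzylic CH2 groups.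
- The fallback replaces electrophilic oxidation by deprotonation, borylation and oxidation.
- It sets out from 14, which LDA in THF at −78 °C converts into {5,7-bis(benzyloxy)-2-[5-(benzyloxy)-2,4-dimethoxyphenyl]-6,8-dimethoxy-4-oxo-4H-chromen-3-yl}lithium F4.
- B(OMe)3 traps this as dimethyl {5,7-bis(benzyloxy)-2-[5-(benzyloxy)-2,4-dimethoxyphenyl]-6,8-dimethoxy-4-oxo-4H-chromen-3-yl}boronate F5.
- H2O2 in AcOH oxidises the C–B bond, and the fallback comes back to the route at 16.

## Further compounds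
F1 | step 3 | (E)-1-[2,4-bis(benzyloxy)-3,5-dibromo-6-hydroxyphenyl]-3-[5-(benzyloxy)-2,4-dimethoxyphenyl]prop-2-en-1-one | COc1cc(OC)c(/C=C/C(=O)c2c(O)c(Br)c(OCc3ccccc3)c(Br)c2OCc2ccccc2)cc1OCc1ccccc1
F2 | step 3 | 5,7-bis(benzyloxy)-2-[5-(benzyloxy)-2,4-dimethoxyphenyl]-6,8-dibromo-4H-chromen-4-one | COc1cc(OC)c(-c2cc(=O)c3c(OCc4ccccc4)c(Br)c(OCc4ccccc4)c(Br)c3o2)cc1OCc1ccccc1
F3 | step 8 | rac-trans-5,7-bis(benzyloxy)-2-[5-(benzyloxy)-2,4-dimethoxyphenyl]-3-hydroxy-6,8-dimethoxychroman-4-one (racemate, 2R,3R enantiomer drawn) | COc1cc(OC)c([C@@H]2[C@H](C(=O)c3c(OCc4ccccc4)c(OC)c(OCc4ccccc4)c(OC)c3O2)O)cc1OCc1ccccc1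
F4 | step 9 | {5,7-bis(benzyloxy)-2-[5-(benzyloxy)-2,4-dimethoxyphenyl]-6,8-dimethoxy-4-oxo-4H-chromen-3-yl}lithium | COc1cc(OC)c(-c2oc3c(OC)c(OCc4ccccc4)c(OC)c(OCc4ccccc4)c3c(=O)c2[Li])cc1OCc1ccccc1
F5 | step 9 | dimethyl {5,7-bis(benzyloxy)-2-[5-(benzyloxy)-2,4-dimethoxyphenyl]-6,8-dimethoxy-4-oxo-4H-chromen-3-yl}boronate | COc1cc(OC)c(-c2oc3c(OC)c(OCc4ccccc4)c(OC)c(OCc4ccccc4)c3c(=O)c2B(OC)OC)cc1OCc1ccccc1
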